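## The problem

1. The target is a 2,3-dihydro-1-benzofuran: benzo ring A is fused to dihydrofuran ring B through C3a and C7a, with O1 on C7a.
2. Ring B carries two adjacent stereocenters that must be trans: C2 (R), bonded to O1 and to the α-carbon of a 1-formylvinyl group, and C3 (S), a benzylic carbon bearing a 3-methylbutanoate. These two centers can control each other.
3. C5 of ring A, para to O1, carries a 1-acyloxyethyl group. Its carbinol carbon (R) is too far from ring B to be controlled by it, and its acyl group is (R)-2-methylbutanoyl, with an epimerisable α-stereocenter. Two secondary benzylic alcohols must therefore receive two different acyl groups.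
4. The C3 ester is benzylic with O1 ortho to it and C2–H next to it, so acid ionises it and ring B aromatises to a benzofuran. A free phenoxide at O1 would expel either benzylic ester (ortho or para) as a quinone methide, so both esters can only be installed after O1 is alkylated.
5. The C2 side chain is the aryl ether of a Morita–Baylis–Hillman-type allylic alcohol. Nucleophilic amines or phosphines can open ring B by SN2′ attack on the enal, so the aldehyde has to appear last, under neutral and non-nucleophilic conditions.
6. The feature that makes the key step possible: C3 is a carbinol carbon on C3a, ortho to the O1-bearing C7a, which is the formyl carbon of a salicylaldehyde. C2 is a single sp3 carbon bonded to both C3 and O1 and carrying a 2-substituted vinyl group. Such a carbon can be delivered as an allylic sulfonium ylide, which acts first as a nucleophile towards C3 and then as an electrophile towards O1.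

## Retrosynthesis

**Formyl group (16 → 15 → 14).** No C–C bond is cut. The formyl carbon of target 16 is lowered to the primary allylic alcohol 15, which is masked as the 4-methoxybenzyl (PMB) ether 14. The alternative, allylic oxidation of an isopropenyl methyl group, would have to compete with the C2–H methine (tertiary, allylic, α to O1). Carrying the oxygen from the start avoids that choice. The forward steps ask only for DDQ and MnO2 to leave two esters and the allylic aryl ether alone.

**Side-chain ester and carbinol (14 → 12 + 13; 12 → 11).** The acyl–O bond of the side-chain ester is cut to alcohol 12 and commercial (R)-2-methylbutanoic acid 13. The carbinol C–H bond is then cut to aryl methyl ketone 11. Keeping C5 as an acetyl group until this point has three advantages: it tolerates the phenoxide chemistry of the key step, it gives each alcohol its own acylation step, and it lets a catalyst set the remote stereocenter. The forward reduction must be catalyst-controlled and must not touch the C3 ester.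

**C3 ester (11 → 9 + 10).** The acyl–O bond at C3 is cut to alcohol 9 and 3-methylbutanoic anhydride 10. At this stage 9 has a single hydroxyl group, so no selectivity is asked for.

**Ring B (9 → 6 + 5, through 7 and 8).** Two bonds are cut at once, C2–C3 and O1–C2. This leaves 5-acetyl-2-hydroxybenzaldehyde 6 and the chiral allylic sulfonium salt 5. In the forward direction ylide 7 gives trans-epoxide 8, which the phenoxide opens at C2. Cutting only O1–C2 would leave an acyclic diol that needs protection, olefination, oxidation and a selective cyclisation. Cutting both bonds reduces ring B and both of its stereocenters to one flat aldehyde and one reagent. The forward reaction must control the face of the aldehyde, give the trans-epoxide, and open it at C2 with inversion.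

**Sulfonium salt (5 → 3 + 4; 3 → 1 + 2).** The S–C bond is cut to allylic chloride 3 and C2-symmetric sulfide 4. The ether C–O bond of 3 is cut to 4-methoxybenzyl alcohol 1 and the symmetric dichloride 2. Both steps are simple alkylations.

## Roads not taken

**Alternative 1 (the most obvious): cut O1–C2 only.**
- Forward: aldehyde 6, with its phenol silylated, is olefinated to the (E)-diene A1. Osmium-catalysed asymmetric dihydroxylation (K2OsO2(OH)4, chiral phthalazine ligand) of the styrene-type double bond and desilylation give syn-diol A2. Mitsunobu closure of the phenol onto C2 with inversion forms ring B. Acylation, reduction and acylation give the isopropenyl diester A3, and SeO2 oxidises its methyl group.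
- Why the chosen plan is better: the ring stereocenters are set in two operations on a protected substrate. The cyclisation must activate the allylic C2 hydroxyl next to a benzylic C3 hydroxyl that ionises more easily. The final ene oxidation must choose the methyl group over the C2–H methine, where attack would open ring B. The route is several steps longer.

**Alternative 2: ring contraction of a chromane by a 1,2-shift of the ring oxygen.**
- Forward: chromene A4 undergoes Jacobsen epoxidation with (R,R)-(salen)MnCl to epoxide A5. Opening at C4 with 3-methylbutanoic acid gives trans hydroxy ester A6. Triflation of the C3 hydroxyl lets O1 migrate from C2 to C3 with inversion, and proton loss from the tertiary cation gives A7 with both ring stereocenters.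
- Why the chosen plan is better: in activated A6 the bonds anti to the leaving group are C2–O1 and C4–C4a, and after a ring flip the trans C4 ester carbonyl reaches the back of C3. Neighbouring-group displacement by the ester and aryl migration therefore compete with the wanted shift. O1 is also a poor donor because its lone pair is drawn into the para acetyl group. A7 carries an isopropenyl group, so the late allylic oxidation problem returns.

**Alternative 3: cut C2–C3 and C7a–O1.**
- Forward: fluoro aldehyde A8 and allylidene diester A9 are coupled by iridium-catalysed transfer-hydrogenative (α-acyloxy)allylation ([Ir(cod)Cl]2, chiral bisphosphine, 2-propanol) to the anti hydroxy ester A10. Base then moves the ester from the C2 oxygen to the C3 oxygen, and the freed C2 alkoxide closes ring B by SNAr at C7a, activated by the para acetyl group. This converges on 11.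
- Why the chosen plan is better: the anti course of this allylation rests on the acyloxy group sitting syn on the π-allyl. A substituent on the central allyl carbon, as in A9, pushes that group anti and so towards the cis ring. A8 and A9 also need their own preparations (three steps for A9), so the run-up to 11 is longer.

Key step: step 3

Assumption: ylides of sulfide 4 (treated as a purchasable reagent) are taken to add to the formyl group with the facial sense that gives the (2S,3S)-epoxide, by analogy with the (S,S)-epoxides formed from its benzylic ylides; if the allylic ylide shows the opposite sense, the enantiomer of 4 is used.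

## Route

Step 1
Reactants: 1 4-methoxybenzyl alcohol; 2 3-chloro-2-(chloromethyl)prop-1-ene
Product: 3 1-({[2-(chloromethyl)prop-2-en-1-yl]oxy}methyl)-4-methoxybenzene
Conditions: NaH, THF/DMF, 0 °C; then 2 (3 equiv), Bu4NI (cat.), rt
Reagents that add atoms: none
Why: Williamson ether synthesis on a symmetric bis-allylic dichloride; the excess of 2 keeps the second chloride intact, and SN2 and SN2′ attack give the same product. No stereocenter is formed.

Step 2
Reactants: 3 1-({[2-(chloromethyl)prop-2-en-1-yl]oxy}methyl)-4-methoxybenzene; 4 (2R,5R)-2,5-dimethylthiolane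
Product: 5 (2R,5R)-1-(2-{[(4-methoxybenzyl)oxy]methyl}prop-2-en-1-yl)-2,5-dimethylthiolan-1-ium tetrafluoroborate
Conditions: AgBF4, CH2Cl2, rt, dark
Reagents that add atoms: silver tetrafluoroborate [Ag+].F[B-](F)(F)F
Why: S-alkylation of the sulfide by the allylic chloride, driven by precipitation of AgCl; attack at either allylic terminus gives the same salt. Because 4 is C2-symmetric its two lone pairs are equivalent, so sulfur is not a stereocenter and 5 is a single isomer.

Step 3
Reactants: 5 (2R,5R)-1-(2-{[(4-methoxybenzyl)oxy]methyl}prop-2-en-1-yl)-2,5-dimethylthiolan-1-ium tetrafluoroborate; 6 5-acetyl-2-hydroxybenzaldehyde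
Product: 9 1-[(2R,3S)-3-hydroxy-2-{3-[(4-methoxybenzyl)oxy]prop-1-en-2-yl}-2,3-dihydro-1-benzofuran-5-yl]ethan-1-one, via sulfonium ylide 7 (not isolated), via trans-epoxy phenolate 8 (not isolated)
Conditions: KOH, MeCN/H2O (9:1), 0 °C to 40 °C
Reagents that add atoms: none
Why: KOH forms the phenoxide of 6 and deprotonates 5 at the allylic CH2 to give ylide 7, which adds to the formyl carbon (more electrophilic than the acetyl carbon) to an anti-betaine; its alkoxide displaces the sulfide in a 3-exo-tet closure to trans-epoxide 8 and returns sulfide 4. The phenoxide O1 then opens 8 at the allylic epoxide carbon C2 in a 5-endo-tet SN2 reaction with inversion, which closes ring B and leaves the epoxide oxygen on C3 as the hydroxyl group. The closest known reactions are the sulfur-ylide (Corey–Chaykovsky-type) epoxidation of aldehydes with chiral sulfonium salts and the conversion of salicylaldehydes into 2,3-dihydrobenzofuran-3-ols by sulfur ylides. C3 is set by reagent control: the C2-symmetric thiolane ring exposes one face of the ylide carbon and so fixes which face of the formyl group is attacked (see the assumption above). C2 is set relative to C3: the 2-substituted allyl ylide should favour the anti-betaine and hence the trans-epoxide, and inversion at C2 in the ring closure turns (2S,3S)-8 into the 2,3-trans (2R,3S) product. The step needs O1 to attack C2 and not the terminal =CH2 or the sulfonium carbon of the betaine: attack at C2 gives the five-membered ring, SN2′ attack would give a seven-membered ring, and epoxide closure of the betaine should be faster than displacement by the weakly nucleophilic acyl-substituted phenoxide. As a phenoxide the substrate is also deactivated towards aldol condensation between its acetyl and formyl groups.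

Step 4
Reactants: 9 1-[(2R,3S)-3-hydroxy-2-{3-[(4-methoxybenzyl)oxy]prop-1-en-2-yl}-2,3-dihydro-1-benzofuran-5-yl]ethan-1-one; 10 3-methylbutanoic anhydride
Product: 11 (2R,3S)-5-acetyl-2-{3-[(4-methoxybenzyl)oxy]prop-1-en-2-yl}-2,3-dihydro-1-benzofuran-3-yl 3-methylbutanoate
Conditions: DMAP (cat.), pyridine, CH2Cl2, 0 °C to rt
Reagents that add atoms: none
Why: DMAP-catalysed acyl transfer to the only hydroxyl group; the basic, non-ionising conditions leave the C3–O bond intact, so C3 keeps its configuration. Acylating here, while C5 still carries the ketone, decides which alcohol receives which acyl group.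

Step 5
Reactants: 11 (2R,3S)-5-acetyl-2-{3-[(4-methoxybenzyl)oxy]prop-1-en-2-yl}-2,3-dihydro-1-benzofuran-3-yl 3-methylbutanoate
Product: 12 (2R,3S)-5-[(1R)-1-hydroxyethyl]-2-{3-[(4-methoxybenzyl)oxy]prop-1-en-2-yl}-2,3-dihydro-1-benzofuran-3-yl 3-methylbutanoate
Conditions: RuCl(p-cymene)[(R,R)-TsDPEN] (1 mol%), HCO2H/Et3N (5:2), EtOAc, 30 °C
Reagents that add atoms: none
Why: Noyori asymmetric transfer hydrogenation; the (R,R)-TsDPEN complex delivers hydride to the face of an aryl methyl ketone that gives the (R)-carbinol, under catalyst control independent of the remote ring stereocenters. Esters, the PMB ether and the 1,1-disubstituted alkene are inert, and any minor enantiomer from step 3 becomes a separable diastereomer here.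

Step 6
Reactants: 12 (2R,3S)-5-[(1R)-1-hydroxyethyl]-2-{3-[(4-methoxybenzyl)oxy]prop-1-en-2-yl}-2,3-dihydro-1-benzofuran-3-yl 3-methylbutanoate; 13 (2R)-2-methylbutanoic acid
Product: 14 (2R,3S)-2-{3-[(4-methoxybenzyl)oxy]prop-1-en-2-yl}-5-[(1R)-1-{[(2R)-2-methylbutanoyl]oxy}ethyl]-2,3-dihydro-1-benzofuran-3-yl 3-methylbutanoate
Conditions: N,N'-diisopropylcarbodiimide, DMAP (cat.), CH2Cl2, 0 °C
Reagents that add atoms: none
Why: Steglich esterification; carbodiimide activation at low temperature with substoichiometric DMAP limits epimerisation at the α-carbon of 13. The carbinol C–O bond is not broken, so the (R) configuration is retained.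

Step 7
Reactants: 14 (2R,3S)-2-{3-[(4-methoxybenzyl)oxy]prop-1-en-2-yl}-5-[(1R)-1-{[(2R)-2-methylbutanoyl]oxy}ethyl]-2,3-dihydro-1-benzofuran-3-yl 3-methylbutanoate
Product: 15 (2R,3S)-2-(3-hydroxyprop-1-en-2-yl)-5-[(1R)-1-{[(2R)-2-methylbutanoyl]oxy}ethyl]-2,3-dihydro-1-benzofuran-3-yl 3-methylbutanoate
Conditions: DDQ, CH2Cl2/pH 7 buffer, 0 °C
Reagents that add atoms: none
Why: Oxidative cleavage of the PMB ether by DDQ; the ether oxygen stabilises the 4-methoxybenzyl cation, whereas the benzylic positions of ring A carry deactivating acyloxy groups. The neutral, buffered medium leaves both esters and the allylic aryl ether untouched.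

Step 8
Reactants: 15 (2R,3S)-2-(3-hydroxyprop-1-en-2-yl)-5-[(1R)-1-{[(2R)-2-methylbutanoyl]oxy}ethyl]-2,3-dihydro-1-benzofuran-3-yl 3-methylbutanoate
Product: 16 (1R)-1-[(2R,3S)-3-[(3-methylbutanoyl)oxy]-2-(3-oxoprop-1-en-2-yl)-2,3-dihydro-1-benzofuran-5-yl]ethyl (2R)-2-methylbutanoate
Conditions: MnO2 (activated), CH2Cl2, rt
Reagents that add atoms: none
Why: MnO2 oxidises the primary allylic alcohol selectively to the enal on a solid surface, without acid, base or nucleophile. The SN2′-labile O1–C2 bond and the acid-labile C3 ester should survive, and no stereocenter is touched.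

## Compound list

1 | 4-methoxybenzyl alcohol | COc1ccc(CO)cc1 | starting material
2 | 3-chloro-2-(chloromethyl)prop-1-ene | C=C(CCl)CCl | starting material
3 | 1-({[2-(chloromethyl)prop-2-en-1-yl]oxy}methyl)-4-methoxybenzene | C=C(CCl)COCc1ccc(OC)cc1 | intermediate
4 | (2R,5R)-2,5-dimethylthiolane | C[C@@H]1CC[C@@H](C)S1 | starting material
5 | (2R,5R)-1-(2-{[(4-methoxybenzyl)oxy]methyl}prop-2-en-1-yl)-2,5-dimethylthiolan-1-ium tetrafluoroborate | C[C@@H]1CC[C@@H](C)[S+]1CC(=C)COCc1ccc(OC)cc1.F[B-](F)(F)F | intermediate
6 | 5-acetyl-2-hydroxybenzaldehyde | CC(=O)c1ccc(O)c(C=O)c1 | starting material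
7 | sulfonium ylide of 5, (2R,5R)-2,5-dimethylthiolanium 2-{[(4-methoxybenzyl)oxy]methyl}prop-2-en-1-ylide | C[C@@H]1CC[C@@H](C)[S+]1[CH-]C(=C)COCc1ccc(OC)cc1 | intermediate (not isolated)
8 | potassium 4-acetyl-2-[(2S,3S)-3-{3-[(4-methoxybenzyl)oxy]prop-1-en-2-yl}oxiran-2-yl]phenolate | [K+].[O-]c1ccc(C(C)=O)cc1[C@@H]1O[C@H]1C(=C)COCc1ccc(OC)cc1 | intermediate (not isolated)
9 | 1-[(2R,3S)-3-hydroxy-2-{3-[(4-methoxybenzyl)oxy]prop-1-en-2-yl}-2,3-dihydro-1-benzofuran-5-yl]ethan-1-one | C=C(COCc1ccc(OC)cc1)[C@H]1Oc2ccc(C(C)=O)cc2[C@@H]1O | intermediate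
10 | 3-methylbutanoic anhydride | CC(C)CC(=O)OC(=O)CC(C)C | starting material
11 | (2R,3S)-5-acetyl-2-{3-[(4-methoxybenzyl)oxy]prop-1-en-2-yl}-2,3-dihydro-1-benzofuran-3-yl 3-methylbutanoate | C=C(COCc1ccc(OC)cc1)[C@H]1Oc2ccc(C(C)=O)cc2[C@@H]1OC(=O)CC(C)C | intermediate
12 | (2R,3S)-5-[(1R)-1-hydroxyethyl]-2-{3-[(4-methoxybenzyl)oxy]prop-1-en-2-yl}-2,3-dihydro-1-benzofuran-3-yl 3-methylbutanoate | C=C(COCc1ccc(OC)cc1)[C@H]1Oc2ccc([C@@H](C)O)cc2[C@@H]1OC(=O)CC(C)C | intermediate
13 | (2R)-2-methylbutanoic acid | CC[C@@H](C)C(=O)O | starting material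
14 | (2R,3S)-2-{3-[(4-methoxybenzyl)oxy]prop-1-en-2-yl}-5-[(1R)-1-{[(2R)-2-methylbutanoyl]oxy}ethyl]-2,3-dihydro-1-benzofuran-3-yl 3-methylbutanoate | C=C(COCc1ccc(OC)cc1)[C@H]1Oc2ccc([C@@H](C)OC(=O)[C@H](C)CC)cc2[C@@H]1OC(=O)CC(C)C | intermediate
15 | (2R,3S)-2-(3-hydroxyprop-1-en-2-yl)-5-[(1R)-1-{[(2R)-2-methylbutanoyl]oxy}ethyl]-2,3-dihydro-1-benzofuran-3-yl 3-methylbutanoate | C=C(CO)[C@H]1Oc2ccc([C@@H](C)OC(=O)[C@H](C)CC)cc2[C@@H]1OC(=O)CC(C)C | intermediate
16 | (1R)-1-[(2R,3S)-3-[(3-methylbutanoyl)oxy]-2-(3-oxoprop-1-en-2-yl)-2,3-dihydro-1-benzofuran-5-yl]ethyl (2R)-2-methylbutanoate | C=C(C=O)[C@H]1Oc2ccc([C@@H](C)OC(=O)[C@H](C)CC)cc2[C@@H]1OC(=O)CC(C)C | target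

## Step count and least certain steps

Total steps: 8. Longest linear sequence: 8 (steps 1 to 8; compounds 4, 6, 10 and 13 are purchased).

**Step 3 (key step).** Three things are most likely to go wrong. Facial selectivity may erode if addition of the ylide to the deactivated phenoxide aldehyde becomes reversible. The phenoxide may displace the sulfide directly from the betaine before the epoxide forms, which would lead to the cis ring. Base may also cause self-condensation between acetyl and formyl groups.

Fallback: setting out from 6, silylation (t-BuMe2SiCl, imidazole) gives 5-acetyl-2-[(tert-butyldimethylsilyl)oxy]benzaldehyde F1, an ordinary aromatic aldehyde. The ylide is preformed from 5 with KN(SiMe3)2 in THF at −78 °C and epoxidises F1 to the silyl-protected trans-vinyl epoxide 1-{4-[(tert-butyldimethylsilyl)oxy]-3-[(2S,3S)-3-{3-[(4-methoxybenzyl)oxy]prop-1-en-2-yl}oxiran-2-yl]phenyl}ethan-1-one F2. F2 is isolated and purified, and Bu4NF in THF then frees the phenoxide, which closes ring B and returns to 9.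

**Step 5.** Hydride transfer to the electron-rich aryl ketone may be slow, and prolonged exposure to formic acid may ionise the C3 ester, with loss of the acid and aromatisation of ring B.

Fallback: from 11 the ketone is reduced at pH 7 with an (R)-selective NADPH-dependent alcohol dehydrogenase (cofactor recycled with 2-propanol). This gives 12 directly with no acid present and makes no new compound.

**Step 6.** The activated acyl species may epimerise at the α-carbon of 13 (enolisation or ketene formation), and the p-alkoxybenzylic alcohol may ionise.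

Fallback: setting out from 13, transvinylation with vinyl acetate (Pd(OAc)2 catalyst) gives ethenyl (2R)-2-methylbutanoate F3. Candida antarctica lipase B in toluene then transfers the acyl group from F3 to alcohol 12, which returns to 14. The acid is never activated chemically, and the enzyme acylates only the (R)-carbinol, so it also checks the outcome of step 5.

**Step 7.** DDQ may oxidise ring A through charge transfer or hydride abstraction at its two oxygenated benzylic positions, now that the deactivating acetyl group is gone.

Fallback: the PMB group is removed earlier, from 11, where the acetyl group still deactivates ring A. DDQ gives (2R,3S)-5-acetyl-2-(3-hydroxyprop-1-en-2-yl)-2,3-dihydro-1-benzofuran-3-yl 3-methylbutanoate F4. Silylation gives (2R,3S)-5-acetyl-2-(3-{[tert-butyl(dimethyl)silyl]oxy}prop-1-en-2-yl)-2,3-dihydro-1-benzofuran-3-yl 3-methylbutanoate F5. The reduction and esterification conditions of the main route then give the alcohol (2R,3S)-2-(3-{[tert-butyl(dimethyl)silyl]oxy}prop-1-en-2-yl)-5-[(1R)-1-hydroxyethyl]-2,3-dihydro-1-benzofuran-3-yl 3-methylbutanoate F6 and the diester (2R,3S)-2-(3-{[tert-butyl(dimethyl)silyl]oxy}prop-1-en-2-yl)-5-[(1R)-1-{[(2R)-2-methylbutanoyl]oxy}ethyl]-2,3-dihydro-1-benzofuran-3-yl 3-methylbutanoate F7. HF·pyridine in THF then returns to 15.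

## Further compounds

F1 | step 3 | 5-acetyl-2-[(tert-butyldimethylsilyl)oxy]benzaldehyde | CC(=O)c1ccc(O[Si](C)(C)C(C)(C)C)c(C=O)c1
F2 | step 3 | 1-{4-[(tert-butyldimethylsilyl)oxy]-3-[(2S,3S)-3-{3-[(4-methoxybenzyl)oxy]prop-1-en-2-yl}oxiran-2-yl]phenyl}ethan-1-one | CC(=O)c1ccc(O[Si](C)(C)C(C)(C)C)c(c1)[C@@H]1O[C@H]1C(=C)COCc1ccc(OC)cc1
F0 | step 5 | none | none
F3 | step 6 | ethenyl (2R)-2-methylbutanoate | C=COC(=O)[C@H](C)CC
F4 | step 7 | (2R,3S)-5-acetyl-2-(3-hydroxyprop-1-en-2-yl)-2,3-dihydro-1-benzofuran-3-yl 3-methylbutanoate | C=C(CO)[C@H]1Oc2ccc(C(C)=O)cc2[C@@H]1OC(=O)CC(C)C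
F5 | step 7 | (2R,3S)-5-acetyl-2-(3-{[tert-butyl(dimethyl)silyl]oxy}prop-1-en-2-yl)-2,3-dihydro-1-benzofuran-3-yl 3-methylbutanoate | C=C(CO[Si](C)(C)C(C)(C)C)[C@H]1Oc2ccc(C(C)=O)cc2[C@@H]1OC(=O)CC(C)C
F6 | step 7 | (2R,3S)-2-(3-{[tert-butyl(dimethyl)silyl]oxy}prop-1-en-2-yl)-5-[(1R)-1-hydroxyethyl]-2,3-dihydro-1-benzofuran-3-yl 3-methylbutanoate | C=C(CO[Si](C)(C)C(C)(C)C)[C@H]1Oc2ccc([C@@H](C)O)cc2[C@@H]1OC(=O)CC(C)C
F7 | step 7 | (2R,3S)-2-(3-{[tert-butyl(dimethyl)silyl]oxy}prop-1-en-2-yl)-5-[(1R)-1-{[(2R)-2-methylbutanoyl]oxy}ethyl]-2,3-dihydro-1-benzofuran-3-yl 3-methylbutanoate | C=C(CO[Si](C)(C)C(C)(C)C)[C@H]1Oc2ccc([C@@H](C)OC(=O)[C@H](C)CC)cc2[C@@H]1OC(=O)CC(C)C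
A1 | alternative 1 | 1-{4-[(tert-butyldimethylsilyl)oxy]-3-[(1E)-3-methylbuta-1,3-dien-1-yl]phenyl}ethan-1-one | CC(=C)/C=C/c1cc(C(C)=O)ccc1O[Si](C)(C)C(C)(C)C
A2 | alternative 1 | 1-{3-[(1S,2S)-1,2-dihydroxy-3-methylbut-3-en-1-yl]-4-hydroxyphenyl}ethan-1-one | CC(=C)[C@H](O)[C@@H](O)c1cc(C(C)=O)ccc1O
A3 | alternative 1 | (1R)-1-[(2R,3S)-3-[(3-methylbutanoyl)oxy]-2-(prop-1-en-2-yl)-2,3-dihydro-1-benzofuran-5-yl]ethyl (2R)-2-methylbutanoate | CC(=C)[C@H]1Oc2ccc([C@@H](C)OC(=O)[C@H](C)CC)cc2[C@@H]1OC(=O)CC(C)C
A4 | alternative 2 | 1-(2,2-dimethyl-2H-chromen-6-yl)ethan-1-one | CC(=O)c1ccc2OC(C)(C)C=Cc2c1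
A5 | alternative 2 | (3R,4R)-6-acetyl-3,4-epoxy-2,2-dimethyl-3,4-dihydro-2H-chromene | CC(=O)c1ccc2OC(C)(C)[C@@H]3O[C@@H]3c2c1
A6 | alternative 2 | (3R,4S)-6-acetyl-3-hydroxy-2,2-dimethyl-3,4-dihydro-2H-chromen-4-yl 3-methylbutanoate | CC(=O)c1ccc2OC(C)(C)[C@H](O)[C@@H](OC(=O)CC(C)C)c2c1
A7 | alternative 2 | (2R,3S)-5-acetyl-2-(prop-1-en-2-yl)-2,3-dihydro-1-benzofuran-3-yl 3-methylbutanoate | CC(=C)[C@H]1Oc2ccc(C(C)=O)cc2[C@@H]1OC(=O)CC(C)C
A8 | alternative 3 | 5-acetyl-2-fluorobenzaldehyde | CC(=O)c1ccc(F)c(C=O)c1
A9 | alternative 3 | 2-{[(4-methoxybenzyl)oxy]methyl}prop-2-ene-1,1-diyl bis(3-methylbutanoate) | C=C(COCc1ccc(OC)cc1)C(OC(=O)CC(C)C)OC(=O)CC(C)C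
A10 | alternative 3 | (1S,2R)-1-(5-acetyl-2-fluorophenyl)-1-hydroxy-3-{[(4-methoxybenzyl)oxy]methyl}but-3-en-2-yl 3-methylbutanoate | C=C(COCc1ccc(OC)cc1)[C@@H](OC(=O)CC(C)C)[C@@H](O)c1cc(C(C)=O)ccc1F
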